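**Retrosynthetic overview**
1. The strategy rests on ring A, the benzoate ring: C1 bears the ester carbonyl, C2 and C4 the hydroxyls, C6 the 8-hydroxyundecyl chain. It is the aromatized fold of a 3,5,7-trioxoalkanoate ester whose alkoxy oxygen is the C8' oxygen of the ring B undecyl chain.
2. Key disconnection: the ester acyl C–O bond and the ring A C1–C6 bond are broken together, leading back to diketo-dioxinone 12 (a masked acylketene) and ring B alcohol 20.
3. 12 comes from acid 6 ((S)-2-propyloxirane plus an oct-7-enyl Grignard reagent, silylation, RuO4 cleavage) and acetonyl-dioxinone 9 by dianion acylation.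
4. 20 comes from (R)-2-propyloxirane plus a hex-5-enyl Grignard reagent, then hydroboration and B-alkyl Suzuki coupling with bis-MOM 5-bromoresorcinol 18.
5. Ring order: ring B is bought as 5-bromobenzene-1,3-diol; ring A is the only ring formed (step 9); acid removes the MOM and TBS groups last.

Key step: step 9

Assumption: both enantiomers of 2-propyloxirane are used in high enantiomeric purity (bought, or from hydrolytic kinetic resolution), because the two remote carbinol centres come only from these reagents and cannot be enriched later.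

**Route**

Step 1
Reactants: 1 8-bromooct-1-ene; 2 (S)-2-propyloxirane
Product: 4 (S)-tridec-12-en-4-ol, via oct-7-enylmagnesium bromide 3 (not isolated)
Conditions: Mg, THF, rt; then CuI (10 mol %), 2, THF, −30 → 0 °C; aq. NH4Cl
Reagents that add atoms: none
Why: Copper-catalysed SN2 opening of a terminal epoxide by a primary alkyl Grignard reagent takes place at the unsubstituted CH2, so the C–O stereocentre of 2 is not touched and becomes the (S)-carbinol C4 of 4.

Step 2
Reactants: 4 (S)-tridec-12-en-4-ol
Product: 5 (S)-tert-butyldimethyl(tridec-12-en-4-yloxy)silane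
Conditions: TBSCl, imidazole, DMF, rt
Reagents that add atoms: tert-butyldimethylsilyl chloride, CC(C)(C)[Si](C)(C)Cl
Why: Standard imidazole-promoted silylation of a secondary alcohol should mask the hydroxyl, which would otherwise capture the acylketene intramolecularly in step 9.

Step 3
Reactants: 5 (S)-tert-butyldimethyl(tridec-12-en-4-yloxy)silane
Product: 6 (S)-9-(tert-butyldimethylsilyloxy)dodecanoic acid
Conditions: RuCl3 (2 mol %), NaIO4 (4 equiv), MeCN/EtOAc/H2O, rt
Reagents that add atoms: sodium periodate, [Na+].[O-]I(=O)(=O)=O; water, O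
Why: Oxidative cleavage of a monosubstituted alkene by catalytic RuO4 (Sharpless RuCl3/NaIO4 conditions) should give the one-carbon-shorter carboxylic acid directly, and the secondary silyl ether and the remote stereocentre are inert to it.

Step 4
Reactants: 7 2,2,6-trimethyl-4H-1,3-dioxin-4-one
Product: 9 2,2-dimethyl-6-(2-oxopropyl)-4H-1,3-dioxin-4-one, via lithium dienolate 8 (not isolated)
Conditions: LiN(SiMe3)2 (1 equiv), THF, −78 °C; then AcCl (0.5 equiv), −78 °C; aq. NH4Cl
Reagents that add atoms: acetyl chloride, CC(Cl)=O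
Why: Deprotonation of the vinylogous ester at the C6 methyl gives dienolate 8, which is C-acylated at the exocyclic carbon by acetyl chloride (crossed Claisen-type acylation); half of the enolate is held back to take the proton of the more acidic product.

Step 5
Reactants: 6 (S)-9-(tert-butyldimethylsilyloxy)dodecanoic acid; 9 2,2-dimethyl-6-(2-oxopropyl)-4H-1,3-dioxin-4-one
Product: 12 6-[(12S)-12-(tert-butyldimethylsilyloxy)-2,4-dioxopentadecyl]-2,2-dimethyl-4H-1,3-dioxin-4-one, via acyl imidazolide 10 (not isolated), via dilithium dianion 11 (not isolated)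
Conditions: 6, CDI, THF, rt; separately 9 (3 equiv), LiN(i-Pr)2 (6 equiv), THF, −78 °C; add the solution of 10, −78 → −40 °C; aq. NH4Cl; use 12 promptly
Reagents that add atoms: none
Why: Claisen-type acylation of a ketone dianion occurs at the terminal, last-formed carbanion (the former methyl carbon), so imidazolide 10 should deliver the 1,3-diketone; the excess dianion absorbs the N–H of the liberated imidazole and the acidic proton of the product, and the silyl ether and stereocentre are untouched.

Step 6
Reactants: 13 6-bromohex-1-ene; 14 (R)-2-propyloxirane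
Product: 16 (R)-undec-10-en-4-ol, via hex-5-enylmagnesium bromide 15 (not isolated)
Conditions: Mg, THF, rt; then CuI (10 mol %), 14, THF, −30 → 0 °C; aq. NH4Cl
Reagents that add atoms: none
Why: The same copper-catalysed SN2 epoxide opening at the terminal CH2 as in step 1 carries the stereocentre of 14 over unchanged as the (R)-carbinol C4 of 16.

Step 7
Reactants: 17 5-bromobenzene-1,3-diol
Product: 18 1-bromo-3,5-bis(methoxymethoxy)benzene
Conditions: MOMCl, i-Pr2NEt, CH2Cl2, 0 °C → rt
Reagents that add atoms: chloromethyl methyl ether, COCCl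
Why: O-Alkylation of both phenols with chloromethyl methyl ether gives acetal ethers that cannot capture the ketene of step 9 and that fall off under the same acid that removes the silyl ether.

Step 8
Reactants: 16 (R)-undec-10-en-4-ol; 18 1-bromo-3,5-bis(methoxymethoxy)benzene
Product: 20 (R)-11-[3,5-bis(methoxymethoxy)phenyl]undecan-4-ol, via B-alkyl borane 19 (not isolated)
Conditions: 9-BBN (2.3 equiv), THF, 0 °C → rt; then 18, PdCl2(dppf) (5 mol %), K3PO4 (3 M aq.), DMF, 60 °C
Reagents that add atoms: none
Why: Anti-Markovnikov hydroboration of the terminal alkene followed by B-alkyl Suzuki–Miyaura coupling with the aryl bromide joins C11 to ring B; one extra equivalent of 9-BBN is spent as the O-borinate of the free hydroxyl, which the aqueous base hydrolyses, and no bond to the stereocentre is touched.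

Step 9
Reactants: 12 6-[(12S)-12-(tert-butyldimethylsilyloxy)-2,4-dioxopentadecyl]-2,2-dimethyl-4H-1,3-dioxin-4-one (1.3 equiv); 20 (R)-11-[3,5-bis(methoxymethoxy)phenyl]undecan-4-ol
Product: 24 (R)-11-[3,5-bis(methoxymethoxy)phenyl]undecan-4-yl 2-[(S)-8-(tert-butyldimethylsilyloxy)undecyl]-4,6-dihydroxybenzoate, via acylketene 21 (not isolated), via trioxo ester 22 (not isolated), via aldol adduct 23 (not isolated)
Conditions: PhMe (concentrated), 110 °C; cool to rt, add i-PrOH and Cs2CO3, rt; then AcOH, rt → 40 °C
Reagents that add atoms: none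
Why: Near 110 °C the dioxinone ring of 12 undergoes a retro-[4+2] fragmentation that expels acetone and leaves acylketene 21, whose sp carbon is attacked by the secondary hydroxyl of 20 to form the ester acyl C–O bond of trioxo ester 22; this is the established thermolysis and alcohol-trapping chemistry of diketo-dioxinones, and because ring A does not yet exist the acylation is free of the di-ortho hindrance of a 2,6-disubstituted benzoic acid. Cs2CO3 then equilibrates the enolates of 22, and the C2 enolate of the chain (between the ester and the C3 ketone) adds to the C7 ketone in a 6-(enolendo)-exo-trig aldol closure that forms the ring A C1–C6 bond and gives aldol adduct 23. Acidification with AcOH lets 23 lose water and the two remaining ketones enolize, which should deliver the 2,4-dihydroxy-6-alkylbenzoate 24. No lasting stereocentre is made, since the two sp3 ring centres of 23 are erased on aromatization and both carbinol centres are remote from the bond-making. The step needs intermolecular capture of 21 to outrun its own O-cyclization to a 4-hydroxy-2-pyranone, which the high concentration of 20 from the start secures. It also needs the C2-to-C7 aldol fold to win over the C6-to-C1 Claisen closure and over pyranone formation from 22, which is secured because the Claisen path would have to expel a secondary alkoxide under a mild carbonate base and because acid is admitted only after the carbocycle exists.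

Step 10
Reactants: 24 (R)-11-[3,5-bis(methoxymethoxy)phenyl]undecan-4-yl 2-[(S)-8-(tert-butyldimethylsilyloxy)undecyl]-4,6-dihydroxybenzoate
Product: 25 (R)-11-(3,5-dihydroxyphenyl)undecan-4-yl 2,4-dihydroxy-6-[(S)-8-hydroxyundecyl]benzoate (target)
Conditions: HCl (1.25 M in MeOH), MeOH, rt → 40 °C
Reagents that add atoms: none
Why: Acid-catalysed acetal exchange removes both aryl MOM ethers and acid methanolysis removes the TBS ether, while the di-ortho-substituted, hydrogen-bonded benzoate should resist transesterification and no C–O bond at either stereocentre is broken; any 23 carried through would also be dehydrated here.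

**Compound list**
1 | 8-bromooct-1-ene | C=CCCCCCCBr | starting material
2 | (S)-2-propyloxirane | CCC[C@H]1CO1 | starting material
3 | oct-7-enylmagnesium bromide | C=CCCCCCC[Mg]Br | intermediate
4 | (S)-tridec-12-en-4-ol | CCC[C@H](O)CCCCCCCC=C | intermediate
5 | (S)-tert-butyldimethyl(tridec-12-en-4-yloxy)silane | CCC[C@H](O[Si](C)(C)C(C)(C)C)CCCCCCCC=C | intermediate
6 | (S)-9-(tert-butyldimethylsilyloxy)dodecanoic acid | CCC[C@H](O[Si](C)(C)C(C)(C)C)CCCCCCCC(=O)O | intermediate
7 | 2,2,6-trimethyl-4H-1,3-dioxin-4-one | CC1=CC(=O)OC(C)(C)O1 | starting material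
8 | lithium dienolate of 7 (lithium 2,2-dimethyl-6-methylene-6H-1,3-dioxin-4-olate) | [Li+].C=C1C=C([O-])OC(C)(C)O1 | intermediate
9 | 2,2-dimethyl-6-(2-oxopropyl)-4H-1,3-dioxin-4-one | CC(=O)CC1=CC(=O)OC(C)(C)O1 | intermediate
10 | (S)-9-(tert-butyldimethylsilyloxy)-1-(1H-imidazol-1-yl)dodecan-1-one | CCC[C@H](O[Si](C)(C)C(C)(C)C)CCCCCCCC(=O)n1ccnc1 | intermediate
11 | dilithium dianion of 9 | [Li+].[Li+].C=C([O-])C=C1C=C([O-])OC(C)(C)O1 | intermediate
12 | 6-[(12S)-12-(tert-butyldimethylsilyloxy)-2,4-dioxopentadecyl]-2,2-dimethyl-4H-1,3-dioxin-4-one | CCC[C@H](O[Si](C)(C)C(C)(C)C)CCCCCCCC(=O)CC(=O)CC1=CC(=O)OC(C)(C)O1 | intermediate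
13 | 6-bromohex-1-ene | C=CCCCCBr | starting material
14 | (R)-2-propyloxirane | CCC[C@@H]1CO1 | starting material
15 | hex-5-enylmagnesium bromide | C=CCCCC[Mg]Br | intermediate
16 | (R)-undec-10-en-4-ol | CCC[C@@H](O)CCCCCC=C | intermediate
17 | 5-bromobenzene-1,3-diol | Oc1cc(O)cc(Br)c1 | starting material
18 | 1-bromo-3,5-bis(methoxymethoxy)benzene | COCOc1cc(Br)cc(OCOC)c1 | intermediate
19 | 9-[(8R)-8-(9-borabicyclo[3.3.1]nonan-9-yloxy)undecyl]-9-borabicyclo[3.3.1]nonane | CCC[C@@H](OB1C2CCCC1CCC2)CCCCCCCB1C2CCCC1CCC2 | intermediate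
20 | (R)-11-[3,5-bis(methoxymethoxy)phenyl]undecan-4-ol | CCC[C@@H](O)CCCCCCCc1cc(OCOC)cc(OCOC)c1 | intermediate
21 | (S)-15-(tert-butyldimethylsilyloxy)octadec-1-ene-1,3,5,7-tetraone (acylketene) | CCC[C@H](O[Si](C)(C)C(C)(C)C)CCCCCCCC(=O)CC(=O)CC(=O)C=C=O | intermediate
22 | (R)-11-[3,5-bis(methoxymethoxy)phenyl]undecan-4-yl (S)-15-(tert-butyldimethylsilyloxy)-3,5,7-trioxooctadecanoate | CCC[C@H](O[Si](C)(C)C(C)(C)C)CCCCCCCC(=O)CC(=O)CC(=O)CC(=O)O[C@H](CCC)CCCCCCCc1cc(OCOC)cc(OCOC)c1 | intermediate
23 | (R)-11-[3,5-bis(methoxymethoxy)phenyl]undecan-4-yl 2-[(S)-8-(tert-butyldimethylsilyloxy)undecyl]-2-hydroxy-4,6-dioxocyclohexane-1-carboxylate (ring centres undefined, transient) | CCC[C@H](O[Si](C)(C)C(C)(C)C)CCCCCCCC1(O)CC(=O)CC(=O)C1C(=O)O[C@H](CCC)CCCCCCCc1cc(OCOC)cc(OCOC)c1 | intermediate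
24 | (R)-11-[3,5-bis(methoxymethoxy)phenyl]undecan-4-yl 2-[(S)-8-(tert-butyldimethylsilyloxy)undecyl]-4,6-dihydroxybenzoate | CCC[C@H](O[Si](C)(C)C(C)(C)C)CCCCCCCc1cc(O)cc(O)c1C(=O)O[C@H](CCC)CCCCCCCc1cc(OCOC)cc(OCOC)c1 | intermediate
25 | (R)-11-(3,5-dihydroxyphenyl)undecan-4-yl 2,4-dihydroxy-6-[(S)-8-hydroxyundecyl]benzoate | CCC[C@H](O)CCCCCCCc1cc(O)cc(O)c1C(=O)O[C@H](CCC)CCCCCCCc1cc(O)cc(O)c1 | target

**Step count**
Total: 10 steps. Longest linear sequence: 6 steps (steps 1, 2, 3, 5, 9, 10).

**Steps most likely to fail**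

1. Step 9. The acylketene may cyclize on its own enol oxygen or dimerize faster than the hindered secondary alcohol captures it. The acid finish may also stall before dehydration is complete, or begin to strip the acid-labile ethers. The fallback closes ring A first and makes the ester by alkoxide opening of a benzodioxinone; it sets out from 12 and 20 and comes back to the route at 25. Treating 12 with Et3N in CH2Cl2 at rt should fold it by intramolecular aldol condensation with the dioxinone intact, giving (S)-5-[8-(tert-butyldimethylsilyloxy)undecyl]-7-hydroxy-2,2-dimethyl-4H-benzo[d][1,3]dioxin-4-one F1. MOMCl and i-Pr2NEt would cap the free phenol as (S)-5-[8-(tert-butyldimethylsilyloxy)undecyl]-7-(methoxymethoxy)-2,2-dimethyl-4H-benzo[d][1,3]dioxin-4-one F2. Alcohol 20 is deprotonated with NaN(SiMe3)2 in THF to sodium (R)-11-[3,5-bis(methoxymethoxy)phenyl]undecan-4-olate F3. This alkoxide attacks the lactone carbonyl of F2 (0 °C → rt, acetone lost) to give (R)-11-[3,5-bis(methoxymethoxy)phenyl]undecan-4-yl 2-[(S)-8-(tert-butyldimethylsilyloxy)undecyl]-6-hydroxy-4-(methoxymethoxy)benzoate F4. The methanolic HCl of step 10 then removes three MOM groups and the silyl ether to reach 25.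

2. Step 5. Proton transfer may compete with C-acylation, through enolization of the imidazolide or quenching of the dianion by liberated imidazole, and the diketo-dioxinone may cyclize during isolation. The fallback replaces the Claisen acylation by aldol addition and oxidation; it sets out from 5 and 9 and comes back at 12. Ozonolysis of 5 (O3, CH2Cl2, −78 °C; PPh3) should give (S)-9-(tert-butyldimethylsilyloxy)dodecanal F5. Addition of dianion 11 (from 9 and LiN(i-Pr)2, THF, −78 °C) to F5 gives an alkoxide that is not more acidic than the nucleophile, so no excess is consumed. The product is 6-[(12S)-12-(tert-butyldimethylsilyloxy)-4-hydroxy-2-oxopentadecyl]-2,2-dimethyl-4H-1,3-dioxin-4-one F6, as a mixture of C4 epimers. Dess–Martin periodinane in CH2Cl2 oxidizes it to 12.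

3. Step 8. The free hydroxyl consumes 9-BBN, so hydroboration may be incomplete, and the alkylborane may undergo protodeboronation or β-hydride elimination before it couples with the electron-rich aryl bromide. The fallback uses alkyne chemistry; it sets out from 14 and 18 and comes back at 20. Hex-1-yne and n-BuLi give hex-1-ynyllithium F7, which opens 14 at the CH2 in the presence of BF3·OEt2 (THF, −78 °C) to give (R)-undec-6-yn-4-ol F8. The alkyne zipper (KH, 1,3-diaminopropane, 0 °C → rt) moves the triple bond to the chain end without touching the carbinol, giving (R)-undec-10-yn-4-ol F9. Sonogashira coupling with 18 (PdCl2(PPh3)2, CuI, Et3N, 70 °C) gives (R)-11-[3,5-bis(methoxymethoxy)phenyl]undec-10-yn-4-ol F10, and hydrogenation (H2, Pd/C, EtOAc) gives 20.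

**Further compounds**
F1 | step 9 | (S)-5-[8-(tert-butyldimethylsilyloxy)undecyl]-7-hydroxy-2,2-dimethyl-4H-benzo[d][1,3]dioxin-4-one | CCC[C@H](O[Si](C)(C)C(C)(C)C)CCCCCCCc1cc(O)cc2OC(C)(C)OC(=O)c12
F2 | step 9 | (S)-5-[8-(tert-butyldimethylsilyloxy)undecyl]-7-(methoxymethoxy)-2,2-dimethyl-4H-benzo[d][1,3]dioxin-4-one | CCC[C@H](O[Si](C)(C)C(C)(C)C)CCCCCCCc1cc(OCOC)cc2OC(C)(C)OC(=O)c12
F3 | step 9 | sodium (R)-11-[3,5-bis(methoxymethoxy)phenyl]undecan-4-olate | CCC[C@@H]([O-])CCCCCCCc1cc(OCOC)cc(OCOC)c1.[Na+]
F4 | step 9 | (R)-11-[3,5-bis(methoxymethoxy)phenyl]undecan-4-yl 2-[(S)-8-(tert-butyldimethylsilyloxy)undecyl]-6-hydroxy-4-(methoxymethoxy)benzoate | CCC[C@H](O[Si](C)(C)C(C)(C)C)CCCCCCCc1cc(OCOC)cc(O)c1C(=O)O[C@H](CCC)CCCCCCCc1cc(OCOC)cc(OCOC)c1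
F5 | step 5 | (S)-9-(tert-butyldimethylsilyloxy)dodecanal | CCC[C@H](O[Si](C)(C)C(C)(C)C)CCCCCCCC=O
F6 | step 5 | 6-[(12S)-12-(tert-butyldimethylsilyloxy)-4-hydroxy-2-oxopentadecyl]-2,2-dimethyl-4H-1,3-dioxin-4-one | CCC[C@H](O[Si](C)(C)C(C)(C)C)CCCCCCCC(O)CC(=O)CC1=CC(=O)OC(C)(C)O1
F7 | step 8 | hex-1-ynyllithium | [Li]C#CCCCC
F8 | step 8 | (R)-undec-6-yn-4-ol | CCC[C@@H](O)CC#CCCCC
F9 | step 8 | (R)-undec-10-yn-4-ol | CCC[C@@H](O)CCCCCC#C
F10 | step 8 | (R)-11-[3,5-bis(methoxymethoxy)phenyl]undec-10-yn-4-ol | CCC[C@@H](O)CCCCCC#Cc1cc(OCOC)cc(OCOC)c1
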